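The numbers come from no measurement; what happens was integrated by code.

In 10 s of run time, every partner that reacts must first cross from the gas into solution, and at the start none is dissolved.

| flask | substrate | gas | time |
|---|---|---|---|
| Friday's | 5.0 × 10⁻⁴ M | 0.024 mM (held) | 10 s |
| Tuesday's | 0.0010 M | 0.024 mM (held) | 10 s |
| Monday's | 0.0020 M | 0.024 mM (held) | 10 s |

- [product] at the end for Friday's, Tuesday's, Monday's, in this order
- how that number moves from the first to the last of them (falls, then rises / rises all the way / hardly changes / falls all the way / rises, then falls)

    substrate + partner + product → 2 product (k1 = 8.74 × 10⁷ M⁻² s⁻¹)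
    substrate + partner → product (k2 = 1810 M⁻¹ s⁻¹)
    gas ⇌ partner, rate k3*(csat - [partner]) (k3 = 2.93 s⁻¹, csat = 0.024 mM)

- at the start none of partner is dissolved
- "hardly changes" means that all values lie within two and a half points (for a concentration: within two and a half percent of the largest)
- run time (Friday's): 10 s

Both reactions turn one partner into one product, so I count product by counting supply. With [partner] at zero the transfer runs at the supply ceiling, the transfer coefficient times the saturation concentration, 7.03 × 10⁻⁵ M s⁻¹. Over the run that totals 7.03 × 10⁻⁴ M, less than Tuesday's charge but more than Friday's, so in Friday's flask the charge, not that total, is the tighter bound on product.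

The flask falls short of the ceiling by a lag. Partner is lost by a pseudo-first-order process whose coefficient is [substrate] times the sum of the plain constant and the autocatalytic constant times [product]. The two terms are equal at [product] = 2.07 × 10⁻⁵ M. With [partner] steady, each unit of product costs one unit of supply plus the transfer coefficient over that loss coefficient. Summed up to the ceiling's total with [substrate] held at its charge, the lag is 5.96 × 10⁻⁵ M for Monday's and 1.19 × 10⁻⁴ M for Tuesday's, which leaves 6.44 × 10⁻⁴ M and 5.84 × 10⁻⁴ M.

The weak link is Friday's, where the same sum leaves 4.65 × 10⁻⁴ M, 93.0% of the charge, a larger share than in Tuesday's or Monday's, so holding [substrate] at its charge is a poor step for Friday's flask. Letting it fall, the sum has the scale 6.44 × 10⁻⁵ M. One turn from that figure gives 3.29 × 10⁻⁴ M, the next 4.52 × 10⁻⁴ M, and I commit to their middle, 3.91 × 10⁻⁴ M.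

The forecast gives 3.900 × 10⁻⁴ M, 5.500 × 10⁻⁴ M and 6.300 × 10⁻⁴ M, a row that rises all the way, with the reaction “capped by gas transfer”, and my Tuesday's and Monday's figures stand higher than its 5.500 × 10⁻⁴ M and 6.300 × 10⁻⁴ M.

The flasks give 3.97 × 10⁻⁴ M, 5.64 × 10⁻⁴ M and 6.39 × 10⁻⁴ M, and the row rises all the way. Friday's flask keeps 21% of its substrate at 10.0 s. Monday's product is 90.9% of the ceiling's total. At the ceiling, Friday's charge takes 7.11 s, and after 10.0 s Friday's product stands at 56.5% of that total.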